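- Keep one balance in any closed flask of this scheme: each incoming ligand spent frees one leaving ligand, and each starting complex charged stays as starting complex, one of the two exchanged complexes, side product or self-condensation product.

common to all: starting complex 0.55 M; leaving ligand 2.75 M

|  | incoming ligand | remark | time |
|---|---|---|---|
| autumn | 0.37 M | run made earlier |  |
| dawn | 1.3 M | run made earlier |  |
| west | 0.825 M |  | 1.0 h |
| south-west | 0.275 M |  | 1.0 h |
| south | 0.440 M |  | 1.0 h |

| run | time / min | complex with one exchanged / % | complex with two exchanged / % |
|---|---|---|---|
| autumn | 3.00 | 0.6 | 5.5 |
| autumn | 6.00 | 0 | 4.7 |
| autumn | 10.0 | 0 | 4.9 |
| autumn | 15.0 | 0.2 | 3.8 |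
| autumn | 25.0 | 0.3 | 5.5 |
| autumn | 40.0 | 0 | 4.6 |
| dawn | 8.00 | 0 | 33.8 |
| dawn | 15.0 | 0 | 33.4 |
| dawn | 20.0 | 0 | 33.8 |
| dawn | 30.0 | 0 | 33.4 |
| dawn | 40.0 | 0 | 33.5 |

(standard deviation of a reading: 0.5 percentage points)

- in percentages every species weighs as the starting complex in it: one self-condensation product counts as two
- reactions considered so far: starting complex + incoming ligand -> leaving ligand + complex with one exchanged; complex with one exchanged + incoming ligand -> leaving ligand + complex with two exchanged; 2 starting complex -> self-condensation product; complex with one exchanged -> side product

1. which of these holds the largest part of the starting complex at the end of west (complex with one exchanged / starting complex / complex with two exchanged)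
2. which of these holds the largest part of the starting complex at the end of south-west (complex with one exchanged / starting complex / complex with two exchanged)
3. which of these holds the largest part of the starting complex at the end of south (complex with one exchanged / starting complex / complex with two exchanged)
4. how much complex with one exchanged is there at the end of south-west, in percent of the starting complex charged

- Begin with just the two exchanges. With no one-exchanged complex left, autumn's 0.37 M of ligand makes 33.6% of two-exchanged complex, yet its readings average 4.83%.
- Add the loss to side product. That step needs no ligand, while the second exchange runs in proportion to ligand (pseudo-first-order at a given ligand level), so the share going on to two-exchanged complex is ligand/(ligand + branch).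
- Read the branch from dawn. Its ligand, 1.3 M, exceeds the 1.10 M that double exchange of its starting complex takes, so that complex is used up. The mean share is 33.6%, and ligand falls to 0.565 M, averaging 0.933 M.
- This gives 1.84 M, the branch concentration: the ligand concentration at which one-exchanged complex splits evenly between the two routes.
- Reckon west. At most, each starting complex takes 1.31 ligands, so the demand is 0.720 M, below the charge. Starting complex reaches zero, and the mean ligand gives two-exchanged complex 20.1%.
- Reckon south-west, where ligand is the limiting reagent. With share 6.94%, starting complex keeps 53.2% and two-exchanged complex reaches 3.24%.
- Reckon south the same way: 10.7% gives starting complex 27.7%, ahead of two-exchanged complex at 7.70%.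
- Add self-condensation last: it takes no ligand and draws on the leftover starting complex. Reckon south-west's one-exchanged complex as zero: autumn, also charged with less ligand than starting complex, averages 0.183% over its readings, each good to 0.5 percentage points.
- The forecast names starting complex, starting complex and starting complex for west, south-west and south, with one-exchanged complex at 0.05% (0% to 0.2%), holding that “each run is already at equilibrium”. My reckoning differs in west.

    starting complex + incoming ligand → leaving ligand + complex with one exchanged (k = 0.0300 L mol⁻¹ s⁻¹)
    complex with one exchanged + incoming ligand → leaving ligand + complex with two exchanged (k = 0.0540 L mol⁻¹ s⁻¹)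
    2 starting complex → self-condensation product (k = 1.40 × 10⁻⁵ L mol⁻¹ s⁻¹)
    complex with one exchanged → side product (k = 0.0940 s⁻¹)

- West ends with complex with two exchanged at 20.1%, starting complex at 0% and side product at 79.8%, its ligand charge standing below the branch concentration as read from dawn, 1.84 M. In south-west, exchange and side-product loss ran while ligand lasted, with 99.9% of the side-product turnover done by 0.200 h. Afterwards, with ligand at 0% and one-exchanged complex at 0%, starting complex slipped from 52.1% at 0.500 h to 51.4% at 1.00 h as self-condensation product rose from 0.837% to 1.58%.
- Take south-west's neighbour with 0.47 M of ligand: the branch gives share 11.3%, so two-exchanged complex 8.68% and starting complex 23.2%. That neighbour computes to 7.95% and 22.1%, with side product at 69.6%.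

The numbers in the tables come from a simulation on assumed constants.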